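**Plan**

- Retrosynthesis: the 7(11)-alkene is traced back to an isopropenyl ketone. Ring B is opened at C7–C8 (carbonyl-ene) and C8 is taken off C9 (alkyne homologation of a formyl group). The two ester C–O bonds are cut, and ring A is opened at C1–C2 and C5–C10 ([4+2]).
- Enabling feature (eudesmane numbering: C3 angelate, C4 acetate and methyl, C5 ring-fusion H, C10 angular methyl, C7=C11 isopropylidene, C8 ketone; ring A = C1–C5 and C10, ring B = C5–C10): C10 with its methyl and C9 is the α-carbon and formyl group of methacrolein, and C3(O)=C4(CH3) is the enol silane of a methyl enone. Ring A is therefore a Diels–Alder adduct that already carries the C3 oxygen and a handle for oxidation at C4.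
- Forward: a linear silyloxy triene and methacrolein give ring A; the formyl group becomes an ethynyl group (masked C9–C8 aldehyde); C4 and C3 are oxygenated and acylated; ring B closes last by a carbonyl-ene reaction, then oxidation and alkene isomerisation.
- Stereochemistry: C10 from the chiral oxazaborolidinium catalyst; C5 from the exo topology and the (E)-diene; C4 from enol-ether epoxidation anti to the C5 side chain; C3 from hydroxyl-directed hydride delivery (trans-diol); C7 and C8 are transient.

Key step: step 3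

Assumption: the open face of methacrolein bound to the (S)-configured protonated oxazaborolidine is taken from the usual pre-transition-state picture (Re face of the α-carbon); the (R)-catalyst would be used if the sense proved opposite.

Remark: positions are quoted in eudesmane numbering; β is the face of the C10 methyl group, α the face of the C5 hydrogen. Compounds 19 and 20 are drawn as the expected 7β,8α isomers; any C7/C8 epimers converge in steps 12 and 13.

**Route**

Step 1
Reactants: 1 4-methylpent-3-en-1-ol; 2 3-(triphenylphosphoranylidene)butan-2-one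
Product: 4 (3E)-3,7-dimethylocta-3,6-dien-2-one, via 4-methylpent-3-enal 3 (not isolated)
Conditions: Dess–Martin periodinane, CH2Cl2, 0 °C to rt; then 2, 40 °C
Reagents that add atoms: none
Why: Dess–Martin oxidation should give the β,γ-unsaturated aldehyde without base-induced migration of the double bond, and trapping it in the same flask with the acyl-stabilised ylide (Wittig reaction) should give the trisubstituted (E)-enone, as is usual for stabilised ylides.

Step 2
Reactants: 4 (3E)-3,7-dimethylocta-3,6-dien-2-one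
Product: 6 triisopropyl{[(3E)-3,7-dimethylocta-1,3,6-trien-2-yl]oxy}silane, via lithium dienolate 5 (not isolated)
Conditions: LiN(iPr)2, THF, −78 °C; then TIPSOTf, −78 °C to 0 °C
Reagents that add atoms: triisopropylsilyl trifluoromethanesulfonate, `CC(C)[Si](OS(=O)(=O)C(F)(F)F)(C(C)C)C(C)C`
Why: kinetic deprotonation of an enone takes the α'-proton of the acetyl methyl group in preference to the γ-methylene, and O-silylation of the cross-conjugated dienolate (kinetic silyl enol ether formation) leaves the (E)-trisubstituted alkene in place.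

Step 3
Reactants: 6 triisopropyl{[(3E)-3,7-dimethylocta-1,3,6-trien-2-yl]oxy}silane; 7 methacrolein (2-methylprop-2-enal)
Product: 8 (1S,2S)-1,3-dimethyl-2-(3-methylbut-2-en-1-yl)-4-[(triisopropylsilyl)oxy]cyclohex-3-ene-1-carbaldehyde (formyl trans to the prenyl group)
Conditions: (S)-3,3-diphenyl-1-(2-methylphenyl)tetrahydro-1H,3H-pyrrolo[1,2-c][1,3,2]oxazaborole (10 mol %), (CF3SO2)2NH (10 mol %), CH2Cl2, −78 °C to −40 °C
Reagents that add atoms: none
Why: The N-protonated oxazaborolidine binds the formyl oxygen of methacrolein as a chiral Lewis acid, and the electron-rich silyl dienol ether adds in a concerted but asynchronous [4+2] cycloaddition in which its unsubstituted CH2 terminus bonds to the enal β-carbon (C1–C2) ahead of the bond from the prenyl-bearing terminus to the α-carbon (C5–C10). The closest known reaction type is the oxazaborolidinium-catalysed Diels–Alder reaction of α-substituted acroleins with 2-silyloxy-1,3-dienes. Ring A closes in one event as a cyclohexene by suprafacial addition of the s-cis diene across the C=C bond of the enal (an intermolecular cycloaddition, not a chain cyclisation). C10 is controlled by the catalyst: the enal is held s-trans by the B–O bond and a formyl C–H···O contact, one phenyl group covers one face, and the diene is expected on the open Re face of the α-carbon; C5 is controlled by the (E) geometry of the diene together with the exo-formyl topology, which places the aldehyde trans to the prenyl arm. The step needs regio-, exo- and face selectivity: the 2-silyloxy group (para director) and the substituent on the reacting terminus (ortho director) call for the same regioisomer, and the α-methyl group of the dienophile, which makes the exo arrangement of the formyl group the usual one for α-alkyl acroleins, is what should secure the trans relation.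

Step 4
Reactants: 8 (1S,2S)-1,3-dimethyl-2-(3-methylbut-2-en-1-yl)-4-[(triisopropylsilyl)oxy]cyclohex-3-ene-1-carbaldehyde
Product: 9 {[(3R,4S)-4-ethynyl-2,4-dimethyl-3-(3-methylbut-2-en-1-yl)cyclohex-1-en-1-yl]oxy}triisopropylsilane
Conditions: dimethyl (1-diazo-2-oxopropyl)phosphonate, K2CO3, MeOH, 0 °C to rt
Reagents that add atoms: dimethyl (1-diazo-2-oxopropyl)phosphonate, `CC(=O)C(=[N+]=[N-])P(=O)(OC)OC`
Why: the Seyferth–Gilbert homologation in its Ohira–Bestmann form converts the non-enolisable neopentyl aldehyde into a terminal alkyne under carbonate conditions that the hindered silyl enol ether should tolerate, and the added carbon is C8 in a masked form that is inert to the oxidation, reduction and acylations that follow.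

Step 5
Reactants: 9 {[(3R,4S)-4-ethynyl-2,4-dimethyl-3-(3-methylbut-2-en-1-yl)cyclohex-1-en-1-yl]oxy}triisopropylsilane
Product: 11 (2S,3R,4S)-4-ethynyl-2-hydroxy-2,4-dimethyl-3-(3-methylbut-2-en-1-yl)cyclohexan-1-one, via silyloxy epoxide 10 (not isolated)
Conditions: dimethyldioxirane, acetone/CH2Cl2, −78 °C; then HF·pyridine, THF, 0 °C
Reagents that add atoms: dimethyldioxirane, `CC1(C)OO1`
Why: in this Rubottom oxidation the electron-rich tetrasubstituted enol ether should be epoxidised much faster than the prenyl alkene or the alkyne and from the α face, anti to the pseudoaxial prenyl group on C5 (the only axial group on the α face is the slim ethynyl group), and fluoride opening of the silyloxy epoxide then gives the ketol with the 4α-hydroxyl.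

Step 6
Reactants: 11 (2S,3R,4S)-4-ethynyl-2-hydroxy-2,4-dimethyl-3-(3-methylbut-2-en-1-yl)cyclohexan-1-one
Product: 12 (1S,2S,5S,6R)-5-ethynyl-1,5-dimethyl-6-(3-methylbut-2-en-1-yl)cyclohexane-1,2-diol
Conditions: Me4NBH(OAc)3, MeCN/AcOH, −20 °C to rt
Reagents that add atoms: none
Why: in this hydroxyl-directed triacetoxyborohydride reduction (Evans–Saksena type) the tertiary 4α-hydroxyl displaces an acetate on boron and hydride is delivered to C3 from the same α face, which should give the 3β-alcohol (trans-diol) and leave alkyne and alkene untouched.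

Step 7
Reactants: 13 angelic acid ((2Z)-2-methylbut-2-enoic acid)
Product: 14 (2Z)-2-methylbut-2-enoic 2,4,6-trichlorobenzoic anhydride
Conditions: 2,4,6-trichlorobenzoyl chloride, Et3N, toluene, rt; filtered and used as a solution
Reagents that add atoms: 2,4,6-trichlorobenzoyl chloride, `O=C(Cl)c1c(Cl)cc(Cl)cc1Cl`
Why: mixed-anhydride formation of the Yamaguchi type activates the acid without a nucleophilic catalyst, which avoids the addition–elimination path that turns angelates into tiglates.

Step 8
Reactants: 12 (1S,2S,5S,6R)-5-ethynyl-1,5-dimethyl-6-(3-methylbut-2-en-1-yl)cyclohexane-1,2-diol; 14 (2Z)-2-methylbut-2-enoic 2,4,6-trichlorobenzoic anhydride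
Product: 15 (1S,2S,3R,4S)-4-ethynyl-2-hydroxy-2,4-dimethyl-3-(3-methylbut-2-en-1-yl)cyclohexyl (2Z)-2-methylbut-2-enoate
Conditions: toluene, 80 °C
Reagents that add atoms: none
Why: in this Yamaguchi-type esterification the secondary 3β-hydroxyl attacks the angeloyl carbonyl (the trichlorobenzoyl carbonyl is shielded by its two ortho chlorines), the tertiary hydroxyl is too hindered to compete, and the absence of 4-dimethylaminopyridine should preserve the (Z) geometry.

Step 9
Reactants: 15 (1S,2S,3R,4S)-4-ethynyl-2-hydroxy-2,4-dimethyl-3-(3-methylbut-2-en-1-yl)cyclohexyl (2Z)-2-methylbut-2-enoate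
Product: 16 (1S,2S,3R,4S)-2-acetoxy-4-ethynyl-2,4-dimethyl-3-(3-methylbut-2-en-1-yl)cyclohexyl (2Z)-2-methylbut-2-enoate
Conditions: Ac2O, DMAP, Et3N, CH2Cl2, rt to 40 °C
Reagents that add atoms: acetic anhydride, `CC(=O)OC(C)=O`
Why: Steglich-type acyl transfer through the N-acetylpyridinium ion is the standard way to acetylate tertiary alcohols, and migration of the angelate from the secondary to the tertiary oxygen is thermodynamically uphill.

Step 10
Reactants: 16 (1S,2S,3R,4S)-2-acetoxy-4-ethynyl-2,4-dimethyl-3-(3-methylbut-2-en-1-yl)cyclohexyl (2Z)-2-methylbut-2-enoate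
Product: 18 (1S,2S,3R,4R)-2-acetoxy-2,4-dimethyl-3-(3-methylbut-2-en-1-yl)-4-(2-oxoethyl)cyclohexyl (2Z)-2-methylbut-2-enoate, via alkenylborane 17 (not isolated)
Conditions: Cy2BH, THF, 0 °C; then H2O2, pH 7 phosphate buffer, 0 °C to rt
Reagents that add atoms: hydrogen peroxide, `OO`
Why: in this Brown hydroboration–oxidation dicyclohexylborane adds once and anti-Markovnikov to the terminal alkyne much faster than to the trisubstituted prenyl alkene or the α,β-disubstituted enoate, and buffered peroxide oxidation of the (E)-alkenylborane gives the enol and hence the C8 aldehyde without harming the esters.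

Step 11
Reactants: 18 (1S,2S,3R,4R)-2-acetoxy-2,4-dimethyl-3-(3-methylbut-2-en-1-yl)-4-(2-oxoethyl)cyclohexyl (2Z)-2-methylbut-2-enoate
Product: 19 (1S,2S,4aR,6S,7R,8aR)-1-acetoxy-6-hydroxy-1,4a-dimethyl-7-(prop-1-en-2-yl)decahydronaphthalen-2-yl (2Z)-2-methylbut-2-enoate
Conditions: Me2AlCl, CH2Cl2, −78 °C; aqueous HCl work-up
Reagents that add atoms: none
Why: in this intramolecular carbonyl-ene reaction (the citronellal-to-isopulegol type) C7 of the prenyl group attacks the aluminium-activated aldehyde with transfer of an allylic hydrogen, which closes ring B through a chair transition state with both tethers equatorial (trans fusion fixed by C5 and C10) and should place the 8-hydroxyl and 7-isopropenyl groups equatorial.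

Step 12
Reactants: 19 (1S,2S,4aR,6S,7R,8aR)-1-acetoxy-6-hydroxy-1,4a-dimethyl-7-(prop-1-en-2-yl)decahydronaphthalen-2-yl (2Z)-2-methylbut-2-enoate
Product: 20 (1S,2S,4aR,7R,8aR)-1-acetoxy-1,4a-dimethyl-6-oxo-7-(prop-1-en-2-yl)decahydronaphthalen-2-yl (2Z)-2-methylbut-2-enoate
Conditions: Dess–Martin periodinane, CH2Cl2, rt
Reagents that add atoms: none
Why: Dess–Martin oxidation of the secondary alcohol to the C8 ketone is mild enough to leave both esters and the isopropenyl group unchanged.

Step 13
Reactants: 20 (1S,2S,4aR,7R,8aR)-1-acetoxy-1,4a-dimethyl-6-oxo-7-(prop-1-en-2-yl)decahydronaphthalen-2-yl (2Z)-2-methylbut-2-enoate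
Product: 21 (1S,2S,4aR,8aR)-1-acetoxy-1,4a-dimethyl-6-oxo-7-(propan-2-ylidene)decahydronaphthalen-2-yl (2Z)-2-methylbut-2-enoate (CNP0141494.1)
Conditions: DBU, CH2Cl2, rt
Reagents that add atoms: none
Why: base-mediated isomerisation of the β,γ-unsaturated ketone through its C7 dienolate (the isopulegone-to-pulegone type) should move the double bond into conjugation as the tetrasubstituted 7(11)-alkene, the amidine base being too weak and too hindered to cleave the esters or to isomerise the angelate.

**Compound list**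

```
1 | 4-methylpent-3-en-1-ol | CC(C)=CCCO | starting material
2 | 3-(triphenylphosphoranylidene)butan-2-one | CC(=O)C(C)=P(c1ccccc1)(c1ccccc1)c1ccccc1 | starting material
3 | 4-methylpent-3-enal | CC(C)=CCC=O | intermediate
4 | (3E)-3,7-dimethylocta-3,6-dien-2-one | CC(=O)/C(C)=C/CC=C(C)C | intermediate
5 | lithium (3E)-3,7-dimethylocta-1,3,6-trien-2-olate | [Li]OC(=C)/C(C)=C/CC=C(C)C | intermediate
6 | triisopropyl{[(3E)-3,7-dimethylocta-1,3,6-trien-2-yl]oxy}silane | C=C(O[Si](C(C)C)(C(C)C)C(C)C)/C(C)=C/CC=C(C)C | intermediate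
7 | methacrolein (2-methylprop-2-enal) | CC(=C)C=O | starting material
8 | (1S,2S)-1,3-dimethyl-2-(3-methylbut-2-en-1-yl)-4-[(triisopropylsilyl)oxy]cyclohex-3-ene-1-carbaldehyde (formyl trans to prenyl) | O=C[C@@]1(C)CCC(O[Si](C(C)C)(C(C)C)C(C)C)=C(C)[C@@H]1CC=C(C)C | intermediate
9 | {[(3R,4S)-4-ethynyl-2,4-dimethyl-3-(3-methylbut-2-en-1-yl)cyclohex-1-en-1-yl]oxy}triisopropylsilane (ethynyl trans to prenyl) | C#C[C@@]1(C)CCC(O[Si](C(C)C)(C(C)C)C(C)C)=C(C)[C@@H]1CC=C(C)C | intermediate
10 | silyloxy epoxide of 9: the enol ether C=C of 9 carries an epoxide oxygen on the face trans to the prenyl group and cis to the ethynyl group, the other two centres as in 9 | C#C[C@@]1(C)CC[C@@]2(O[Si](C(C)C)(C(C)C)C(C)C)O[C@@]2(C)[C@@H]1CC=C(C)C | intermediate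
11 | (2S,3R,4S)-4-ethynyl-2-hydroxy-2,4-dimethyl-3-(3-methylbut-2-en-1-yl)cyclohexan-1-one | C#C[C@@]1(C)CCC(=O)[C@@](C)(O)[C@@H]1CC=C(C)C | intermediate
12 | (1S,2S,5S,6R)-5-ethynyl-1,5-dimethyl-6-(3-methylbut-2-en-1-yl)cyclohexane-1,2-diol (trans-diol) | C#C[C@@]1(C)CC[C@H](O)[C@@](C)(O)[C@@H]1CC=C(C)C | intermediate
13 | angelic acid ((2Z)-2-methylbut-2-enoic acid) | C/C=C(/C)C(=O)O | starting material
14 | (2Z)-2-methylbut-2-enoic 2,4,6-trichlorobenzoic anhydride | C/C=C(/C)C(=O)OC(=O)c1c(Cl)cc(Cl)cc1Cl | intermediate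
15 | (1S,2S,3R,4S)-4-ethynyl-2-hydroxy-2,4-dimethyl-3-(3-methylbut-2-en-1-yl)cyclohexyl (2Z)-2-methylbut-2-enoate | C#C[C@@]1(C)CC[C@H](OC(=O)/C(C)=C\C)[C@@](C)(O)[C@@H]1CC=C(C)C | intermediate
16 | (1S,2S,3R,4S)-2-acetoxy-4-ethynyl-2,4-dimethyl-3-(3-methylbut-2-en-1-yl)cyclohexyl (2Z)-2-methylbut-2-enoate | C#C[C@@]1(C)CC[C@H](OC(=O)/C(C)=C\C)[C@@](C)(OC(C)=O)[C@@H]1CC=C(C)C | intermediate
17 | (1S,2S,3R,4R)-2-acetoxy-4-[(E)-2-(dicyclohexylboranyl)ethenyl]-2,4-dimethyl-3-(3-methylbut-2-en-1-yl)cyclohexyl (2Z)-2-methylbut-2-enoate | C1CCCCC1B(C1CCCCC1)/C=C/[C@@]1(C)CC[C@H](OC(=O)/C(C)=C\C)[C@@](C)(OC(C)=O)[C@@H]1CC=C(C)C | intermediate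
18 | (1S,2S,3R,4R)-2-acetoxy-2,4-dimethyl-3-(3-methylbut-2-en-1-yl)-4-(2-oxoethyl)cyclohexyl (2Z)-2-methylbut-2-enoate | O=CC[C@@]1(C)CC[C@H](OC(=O)/C(C)=C\C)[C@@](C)(OC(C)=O)[C@@H]1CC=C(C)C | intermediate
19 | (1S,2S,4aR,6S,7R,8aR)-1-acetoxy-6-hydroxy-1,4a-dimethyl-7-(prop-1-en-2-yl)decahydronaphthalen-2-yl (2Z)-2-methylbut-2-enoate (3β-angelate, 4α-acetate, 8α-OH, 7β-isopropenyl, trans-decalin) | C/C=C(/C)C(=O)O[C@H]1CC[C@]2(C)C[C@H](O)[C@@H](C(C)=C)C[C@H]2[C@]1(C)OC(C)=O | intermediate
20 | (1S,2S,4aR,7R,8aR)-1-acetoxy-1,4a-dimethyl-6-oxo-7-(prop-1-en-2-yl)decahydronaphthalen-2-yl (2Z)-2-methylbut-2-enoate | C/C=C(/C)C(=O)O[C@H]1CC[C@]2(C)CC(=O)[C@@H](C(C)=C)C[C@H]2[C@]1(C)OC(C)=O | intermediate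
21 | (1S,2S,4aR,8aR)-1-acetoxy-1,4a-dimethyl-6-oxo-7-(propan-2-ylidene)decahydronaphthalen-2-yl (2Z)-2-methylbut-2-enoate (4α-acetoxy-3β-angeloyloxyeudesm-7(11)-en-8-one, CNP0141494.1) | C/C=C(/C)C(=O)O[C@H]1CC[C@]2(C)CC(=O)C(=C(C)C)C[C@H]2[C@]1(C)OC(C)=O | target
```

**Step count and risks**

Total: 13 steps. Longest linear sequence: 12 steps (steps 1–6 and 8–13, from 1 to 21); step 7 prepares the acylating agent.

Steps most likely to fail:

1. Step 3. The cycloaddition may stall at the hindered, substituted diene terminus, or proceed with poor exo/endo or facial discrimination. The fallback moves stereocontrol from the catalyst to a covalently bound controller; it sets out from diene 6 and returns at aldehyde 8. The methacrylate of (R)-pantolactone F1 (from methacryloyl chloride and (R)-pantolactone, Et3N, CH2Cl2) would be combined with 6 under a chelating Lewis acid (TiCl4, CH2Cl2, −78 °C), a known auxiliary-controlled Diels–Alder reaction type for chiral methacrylates, to give the cycloadduct ester F2. Reduction with LiAlH4 (THF, 0 °C), which leaves the silyl enol ether alone, would release the primary alcohol F3, and Dess–Martin oxidation would give 8. The (S)-lactone would be used if the auxiliary shielded the wrong face.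

2. Step 8. The (Z) geometry may be lost by isomerisation to the tiglate during activation or heating, or acylation of the hindered secondary hydroxyl may be slow. The fallback builds the angelate double bond on the ester instead of carrying it in; it sets out from diol 12 and returns at diester 16. Acylation of the secondary hydroxyl with 2-[bis(2,2,2-trifluoroethoxy)phosphoryl]propanoic acid (DCC, DMAP, CH2Cl2), which has no double bond to isomerise, would give the phosphonopropionate F4. Acetylation of the tertiary hydroxyl (Ac2O, DMAP, Et3N) would give the phosphonate acetate F5. Still–Gennari olefination with acetaldehyde (KN(SiMe3)2, 18-crown-6, THF, −78 °C) would then form the (Z)-2-methylbut-2-enoate under kinetic control and give 16.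

3. Step 9. Acylation of the crowded tertiary hydroxyl may be incomplete, or acyl groups may scramble between O3 and O4 under forcing conditions. The fallback introduces the acetate together with the C4 oxygen, so that no tertiary alcohol is acylated; it sets out from silyl enol ether 9 and returns at diester 16. Oxidation of 9 with Pb(OAc)4 (CH2Cl2, 0 °C; α-acetoxylation of the enol silane, expected anti to the prenyl group as in step 5) would give the 4α-acetoxy ketone F6. Reagent-controlled Corey–Bakshi–Shibata reduction with catecholborane and (R)-1-methyl-3,3-diphenyltetrahydro-1H,3H-pyrrolo[1,2-c][1,3,2]oxazaborole (toluene, −78 °C, conditions that spare the alkyne) would give the 3β-hydroxy 4α-acetate F7. Esterification of F7 with mixed anhydride 14 as in step 8 would give 16.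

**Further compounds**

```
F1 | step 3 | (3R)-4,4-dimethyl-2-oxooxolan-3-yl 2-methylprop-2-enoate | CC(=C)C(=O)O[C@H]1C(=O)OCC1(C)C
F2 | step 3 | (3R)-4,4-dimethyl-2-oxooxolan-3-yl (1S,2S)-1,3-dimethyl-2-(3-methylbut-2-en-1-yl)-4-[(triisopropylsilyl)oxy]cyclohex-3-ene-1-carboxylate | O=C(O[C@H]1C(=O)OCC1(C)C)[C@@]1(C)CCC(O[Si](C(C)C)(C(C)C)C(C)C)=C(C)[C@@H]1CC=C(C)C
F3 | step 3 | [(1S,2R)-1,3-dimethyl-2-(3-methylbut-2-en-1-yl)-4-[(triisopropylsilyl)oxy]cyclohex-3-en-1-yl]methanol | OC[C@@]1(C)CCC(O[Si](C(C)C)(C(C)C)C(C)C)=C(C)[C@@H]1CC=C(C)C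
F4 | step 8 | (1S,2S,3R,4S)-4-ethynyl-2-hydroxy-2,4-dimethyl-3-(3-methylbut-2-en-1-yl)cyclohexyl 2-[bis(2,2,2-trifluoroethoxy)phosphoryl]propanoate (epimers at the phosphonate carbon) | C#C[C@@]1(C)CC[C@H](OC(=O)C(C)P(=O)(OCC(F)(F)F)OCC(F)(F)F)[C@@](C)(O)[C@@H]1CC=C(C)C
F5 | step 8 | (1S,2S,3R,4S)-2-acetoxy-4-ethynyl-2,4-dimethyl-3-(3-methylbut-2-en-1-yl)cyclohexyl 2-[bis(2,2,2-trifluoroethoxy)phosphoryl]propanoate (epimers at the phosphonate carbon) | C#C[C@@]1(C)CC[C@H](OC(=O)C(C)P(=O)(OCC(F)(F)F)OCC(F)(F)F)[C@@](C)(OC(C)=O)[C@@H]1CC=C(C)C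
F6 | step 9 | (1S,2R,3S)-3-ethynyl-1,3-dimethyl-2-(3-methylbut-2-en-1-yl)-6-oxocyclohexyl acetate | C#C[C@@]1(C)CCC(=O)[C@@](C)(OC(C)=O)[C@@H]1CC=C(C)C
F7 | step 9 | (1S,2R,3S,6S)-3-ethynyl-6-hydroxy-1,3-dimethyl-2-(3-methylbut-2-en-1-yl)cyclohexyl acetate | C#C[C@@]1(C)CC[C@H](O)[C@@](C)(OC(C)=O)[C@@H]1CC=C(C)C
```
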